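**Retrosynthetic overview**
- Target: (13S)-15-acetoxylabd-7-en-17-oic acid; the last disconnection is the tert-butyl ester at C17.
- The strategy rests on two features of ring B: C10 is a quaternary ring-fusion carbon that can be generated as a tertiary radical from a C1=C10 alkene of a monocyclic ring A, and the C7=C8 alkene carrying C17 is the olefination product of a C7 aldehyde and a C8 phosphonoacetate carbanion.
- Key disconnections: C9–C10 (radical conjugate addition) and C7=C8 (intramolecular Horner–Wadsworth–Emmons), made in one operation from a ring A aldehyde and an alkylidene phosphonoacetate that carries C8, C9, C17 and the whole C11–C16 chain.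
- Ring A aldehyde: from 2,4,4-trimethylcyclohex-2-enone by enantioselective reduction, Johnson–Claisen chirality transfer (sets C5) and partial reduction. Acceptor: from (S)-citronellol (brings C13) by acetylation, ozonolysis and Knoevenagel condensation.
- Order of rings: ring A is present from the start; ring B is closed last, in the annulation.

Key step: step 7

Remark: labdane numbering is used for all carbons (C1–C10 decalin, C11–C16 side chain, C17 on C8, C18–C20 methyls), and 12 is drawn as the E isomer expected from the condensation; any Z isomer should give the same product because the alkene geometry is lost at the C8 radical.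

**Route**

Step 1
Reactants: 1 2,4,4-trimethylcyclohex-2-en-1-one
Product: 2 (1R)-2,4,4-trimethylcyclohex-2-en-1-ol
Conditions: (S)-2-methyl-CBS-oxazaborolidine [(S)-1-methyl-3,3-diphenyltetrahydro-1H,3H-pyrrolo[1,2-c][1,3,2]oxazaborole] (10 mol%), BH3·SMe2, THF, −20 °C; then MeOH
Reagents that add atoms: none
Why: Corey–Bakshi–Shibata reduction in which the 2-methylalkenyl side of the carbonyl acts as the large group, so that hydride is delivered to one face and the carbinol centre should form with R configuration; this centre is the source of C5.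

Step 2
Reactants: 2 (1R)-2,4,4-trimethylcyclohex-2-en-1-ol; 3 triethyl orthoacetate
Product: 5 ethyl 2-[(1S)-2,6,6-trimethylcyclohex-2-en-1-yl]acetate, via ketene acetal 4 (not isolated)
Conditions: EtCO2H (cat.), neat 3 (5 equiv), 140 °C, EtOH distilled off
Reagents that add atoms: none
Why: Johnson–Claisen rearrangement: the [3,3] shift of ketene acetal 4 is suprafacial on the ring, so the C–O centre of 2 is relayed to the new C–C centre beside the gem-dimethyl carbon (S, the later C5) while the alkene moves to the methyl-bearing position (the later C1=C10).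

Step 3
Reactants: 5 ethyl 2-[(1S)-2,6,6-trimethylcyclohex-2-en-1-yl]acetate
Product: 6 2-[(1S)-2,6,6-trimethylcyclohex-2-en-1-yl]acetaldehyde
Conditions: i-Bu2AlH (1.1 equiv), CH2Cl2, −78 °C; then aq. potassium sodium tartrate
Reagents that add atoms: none
Why: Partial ester reduction stops at the tetrahedral aluminium hemiacetal at −78 °C and releases the aldehyde on work-up; the stereocentre is β to the carbonyl and cannot epimerise.

Step 4
Reactants: 7 (S)-citronellol
Product: 8 (3S)-3,7-dimethyloct-6-en-1-yl acetate
Conditions: Ac2O, pyridine, DMAP (cat.), 0 °C to rt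
Reagents that add atoms: acetic anhydride CC(=O)OC(C)=O
Why: DMAP-catalysed acylation of a primary alcohol, which installs the C15 acetate of the target at the outset and leaves the C13 centre untouched.

Step 5
Reactants: 8 (3S)-3,7-dimethyloct-6-en-1-yl acetate
Product: 10 (3S)-3-methyl-6-oxohexyl acetate, via ozonide 9 (not isolated)
Conditions: O3, CH2Cl2, −78 °C; then PPh3, −78 °C to rt
Reagents that add atoms: ozone [O-][O+]=O
Why: Ozonolysis of the electron-rich trisubstituted alkene (Criegee mechanism) with reductive work-up cleaves off acetone and leaves the C9 aldehyde, the acetate and C13 being inert.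

Step 6
Reactants: 10 (3S)-3-methyl-6-oxohexyl acetate; 11 tert-butyl diethylphosphonoacetate
Product: 12 tert-butyl (2E,6S)-8-acetoxy-2-(diethoxyphosphoryl)-6-methyloct-2-enoate
Conditions: TiCl4, N-methylmorpholine, THF, 0 °C to rt
Reagents that add atoms: none
Why: Knoevenagel condensation through the titanium enolate of 11, whose aldolate eliminates the titanium-bound oxygen and not phosphate, so that C8=C9 is formed with both activating groups retained.

Step 7
Reactants: 6 2-[(1S)-2,6,6-trimethylcyclohex-2-en-1-yl]acetaldehyde; 12 tert-butyl (2E,6S)-8-acetoxy-2-(diethoxyphosphoryl)-6-methyloct-2-enoate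
Product: 14 tert-butyl (1R,4aS,8aS)-1-[(3S)-5-acetoxy-3-methylpentyl]-5,5,8a-trimethyl-1,4,4a,5,6,7,8,8a-octahydronaphthalene-2-carboxylate, via phosphonate aldehyde 13 (not isolated)
Conditions: Fe(acac)3 (30 mol%), PhSiH3 (2.5 equiv), 12 (2 equiv), EtOH/(CH2OH)2, 60 °C; then solvent exchange, LiCl, DBU, MeCN, rt
Reagents that add atoms: none
Why: Proposed new method: the iron hydride generated from Fe(acac)3 and PhSiH3 should transfer a hydrogen atom to C1 of the electron-rich ring A alkene of 6, the tertiary C10 radical should add to C9 of the doubly activated alkene of 12, and the resulting C8 radical should be reduced by divalent iron to the phosphonoacetate carbanion, which ethanol is expected to protonate in part to 13 and which LiCl/DBU regenerates. The closest known reaction types are the Fe(acac)3/PhSiH3 Giese addition of alkene-derived tertiary radicals, radical–polar crossover annulations that close by an aldol step, and the ionic Michael/intramolecular Horner–Wadsworth–Emmons annulation of 2-phosphonoacrylates. Ring B is closed by intramolecular Horner–Wadsworth–Emmons olefination, a 6-exo-trig addition of the C8 carbanion to the C7 aldehyde followed by loss of diethyl phosphate, which leaves C7=C8 conjugated to the C17 ester. C10 is controlled by the C5 stereocentre, because the acceptor must approach ring A trans to the C5 acetaldehyde arm and away from the syn-axial C4 methyl group, which gives the trans ring fusion with an axial C10 methyl. C9 is fixed in the same bond formation by a staggered Felkin-type transition state in which the bulky C8 terminus lies anti to C5, the C9 hydrogen faces the C6 arm and the C11 chain lies anti to the C10 methyl, which should favour the 9R epimer but is the least secure element because C9 cannot be corrected later. The step also needs hydrogen-atom transfer to the ring alkene in preference to the electron-poor alkene and the aldehyde, which the polarity of the iron hydride and of the nucleophilic tertiary radical, supported by an excess of 12, should secure.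

Step 8
Reactants: 14 tert-butyl (1R,4aS,8aS)-1-[(3S)-5-acetoxy-3-methylpentyl]-5,5,8a-trimethyl-1,4,4a,5,6,7,8,8a-octahydronaphthalene-2-carboxylate
Product: 15 (1R,4aS,8aS)-1-[(3S)-5-acetoxy-3-methylpentyl]-5,5,8a-trimethyl-1,4,4a,5,6,7,8,8a-octahydronaphthalene-2-carboxylic acid
Conditions: CF3CO2H/CH2Cl2 (1:4), 0 °C to rt
Reagents that add atoms: none
Why: Acidolysis of the tert-butyl ester by alkyl–oxygen cleavage through the tert-butyl cation should free the C17 acid without touching the primary acetate, the conjugated alkene or any of the four stereocentres.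

**Compound list**

1 | 2,4,4-trimethylcyclohex-2-en-1-one | CC1=CC(C)(C)CCC1=O | starting material
2 | (1R)-2,4,4-trimethylcyclohex-2-en-1-ol | CC1=CC(C)(C)CC[C@H]1O | intermediate
3 | triethyl orthoacetate | CCOC(C)(OCC)OCC | starting material
4 | 1-ethoxy-1-{[(1R)-2,4,4-trimethylcyclohex-2-en-1-yl]oxy}ethene (ketene acetal, not isolated) | CC1=CC(C)(C)CC[C@H]1OC(=C)OCC | intermediate
5 | ethyl 2-[(1S)-2,6,6-trimethylcyclohex-2-en-1-yl]acetate | CCOC(=O)C[C@H]1C(C)(C)CCC=C1C | intermediate
6 | 2-[(1S)-2,6,6-trimethylcyclohex-2-en-1-yl]acetaldehyde | O=CC[C@H]1C(C)(C)CCC=C1C | intermediate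
7 | (S)-citronellol, (3S)-3,7-dimethyloct-6-en-1-ol | OCC[C@@H](C)CCC=C(C)C | starting material
8 | (3S)-3,7-dimethyloct-6-en-1-yl acetate | CC(=O)OCC[C@@H](C)CCC=C(C)C | intermediate
9 | (3S)-5-(5,5-dimethyl-1,2,4-trioxolan-3-yl)-3-methylpentyl acetate (ozonide, not isolated) | CC(=O)OCC[C@@H](C)CCC1OOC(C)(C)O1 | intermediate
10 | (3S)-3-methyl-6-oxohexyl acetate | CC(=O)OCC[C@@H](C)CCC=O | intermediate
11 | tert-butyl diethylphosphonoacetate | CCOP(=O)(CC(=O)OC(C)(C)C)OCC | starting material
12 | tert-butyl (2E,6S)-8-acetoxy-2-(diethoxyphosphoryl)-6-methyloct-2-enoate | CC(=O)OCC[C@@H](C)CC/C=C(/P(=O)(OCC)OCC)C(=O)OC(C)(C)C | intermediate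
13 | tert-butyl (3R,6S)-8-acetoxy-2-(diethoxyphosphoryl)-6-methyl-3-[(1S,2S)-1,3,3-trimethyl-2-(2-oxoethyl)cyclohexyl]octanoate, C2 epimers (not isolated) | CC(=O)OCC[C@@H](C)CC[C@@H](C(C(=O)OC(C)(C)C)P(=O)(OCC)OCC)[C@@]1(C)CCCC(C)(C)[C@@H]1CC=O | intermediate
14 | tert-butyl (1R,4aS,8aS)-1-[(3S)-5-acetoxy-3-methylpentyl]-5,5,8a-trimethyl-1,4,4a,5,6,7,8,8a-octahydronaphthalene-2-carboxylate | CC(=O)OCC[C@@H](C)CC[C@H]1C(C(=O)OC(C)(C)C)=CC[C@H]2C(C)(C)CCC[C@]12C | intermediate
15 | (1R,4aS,8aS)-1-[(3S)-5-acetoxy-3-methylpentyl]-5,5,8a-trimethyl-1,4,4a,5,6,7,8,8a-octahydronaphthalene-2-carboxylic acid | CC(=O)OCC[C@@H](C)CC[C@H]1C(C(=O)O)=CC[C@H]2C(C)(C)CCC[C@]12C | target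

**Step count**

Total step count: 8 (two three-step branches, then two common steps).
Longest linear sequence: 5 steps (1, 2, 3, 7, 8 or 4, 5, 6, 7, 8).

**Steps most likely to fail**

1. Step 7 (Proposed new method). Three processes may defeat it:
   - The hindered C10 radical may be reduced, or may return its hydrogen atom and so move the ring alkene (which could also erase C5), before it adds to the β-substituted acceptor.
   - The addition may proceed with low facial selectivity at C9.
   - Closure may stall if the carbanion is not regenerated cleanly.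

   The fallback uses the known radical–polar crossover annulation that closes by an aldol condensation. It sets out from 10 and 6 and returns to the route at target 15. Aldehyde 10 would be homologated with (triphenylphosphoranylidene)acetaldehyde (toluene, 80 °C) to (3S,6E)-3-methyl-8-oxooct-6-en-1-yl acetate F1. Treatment of 6 and this enal with Fe(acac)3/PhSiH3 (EtOH/(CH2OH)2, 60 °C) should give, by Giese addition of the C10 radical to C9 and aldol closure of the iron enolate onto C7, (13S)-15-acetoxy-7-hydroxylabdan-17-al F2. Dehydration (cat. p-TsOH, toluene, 40 °C) should give (13S)-15-acetoxylabd-7-en-17-al F3. Pinnick oxidation (NaClO2, NaH2PO4, 2-methylbut-2-ene, t-BuOH/H2O) would then give 15 directly, so that steps 6 and 8 fall away. C9 epimers, if formed, would be separated at the enal stage.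

2. Step 6. The enolisable aldehyde may self-condense, the new double bond may migrate out of conjugation under the amine base, and TiCl4 may cleave the tert-butyl ester.

   The fallback builds the alkene by selenoxide elimination instead of condensation. It sets out from 10 and 11 and returns at 12. Reduction of 10 (NaBH4, MeOH, 0 °C) would give (3S)-6-hydroxy-3-methylhexyl acetate F4. Iodination (I2, PPh3, imidazole, CH2Cl2) would give (3S)-6-iodo-3-methylhexyl acetate F5. Alkylation of the sodium salt of 11 (NaH, DMF, rt to 60 °C) would give tert-butyl (6S)-8-acetoxy-2-(diethoxyphosphoryl)-6-methyloctanoate F6. Selenenylation (NaH, PhSeCl, THF, 0 °C) would give tert-butyl (6S)-8-acetoxy-2-(diethoxyphosphoryl)-6-methyl-2-(phenylselanyl)octanoate F7. Oxidation (H2O2, CH2Cl2, 0 °C) would give tert-butyl (6S)-8-acetoxy-2-(diethoxyphosphoryl)-6-methyl-2-(phenylseleninyl)octanoate F8, whose syn-elimination toward C9, the only carbon with a β-hydrogen, gives 12.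

3. Step 2. Acid-promoted ionisation and dehydration of the allylic alcohol may outrun the [3,3] shift, which is slowed because the new bond forms at the carbon beside the quaternary centre.

   The fallback replaces the acid-catalysed orthoester exchange by an ester-enolate (Ireland–Claisen) rearrangement at the acid oxidation level. It sets out from 2 and returns at 6, bypassing 5 and step 3. Acetylation (Ac2O, pyridine, DMAP) would give (1R)-2,4,4-trimethylcyclohex-2-en-1-yl acetate F9. Enolisation and silylation (LiN(i-Pr)2, Me3SiCl, THF, −78 °C) would give 1-(trimethylsilyloxy)-1-{[(1R)-2,4,4-trimethylcyclohex-2-en-1-yl]oxy}ethene F10. Warming to 60 °C would give trimethylsilyl 2-[(1S)-2,6,6-trimethylcyclohex-2-en-1-yl]acetate F11 with the same suprafacial chirality transfer. Aqueous HCl would give 2-[(1S)-2,6,6-trimethylcyclohex-2-en-1-yl]acetic acid F12. Reduction (LiAlH4, Et2O, 0 °C) would give 2-[(1S)-2,6,6-trimethylcyclohex-2-en-1-yl]ethanol F13, and oxidation with Dess–Martin periodinane (CH2Cl2, rt) would give 6.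

**Further compounds**

F1 | step 7 | (3S,6E)-3-methyl-8-oxooct-6-en-1-yl acetate | CC(=O)OCC[C@@H](C)CC/C=C/C=O
F2 | step 7 | (13S)-15-acetoxy-7-hydroxylabdan-17-al, C7 and C8 epimers, 5α-H, 9α-H, 10β-methyl | CC(=O)OCC[C@@H](C)CC[C@H]1C(C=O)C(O)C[C@H]2C(C)(C)CCC[C@]12C
F3 | step 7 | (13S)-15-acetoxylabd-7-en-17-al | CC(=O)OCC[C@@H](C)CC[C@H]1C(C=O)=CC[C@H]2C(C)(C)CCC[C@]12C
F4 | step 6 | (3S)-6-hydroxy-3-methylhexyl acetate | CC(=O)OCC[C@@H](C)CCCO
F5 | step 6 | (3S)-6-iodo-3-methylhexyl acetate | CC(=O)OCC[C@@H](C)CCCI
F6 | step 6 | tert-butyl (6S)-8-acetoxy-2-(diethoxyphosphoryl)-6-methyloctanoate | CC(=O)OCC[C@@H](C)CCCC(C(=O)OC(C)(C)C)P(=O)(OCC)OCC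
F7 | step 6 | tert-butyl (6S)-8-acetoxy-2-(diethoxyphosphoryl)-6-methyl-2-(phenylselanyl)octanoate | CC(=O)OCC[C@@H](C)CCCC([Se]c1ccccc1)(C(=O)OC(C)(C)C)P(=O)(OCC)OCC
F8 | step 6 | tert-butyl (6S)-8-acetoxy-2-(diethoxyphosphoryl)-6-methyl-2-(phenylseleninyl)octanoate | CC(=O)OCC[C@@H](C)CCCC([Se](=O)c1ccccc1)(C(=O)OC(C)(C)C)P(=O)(OCC)OCC
F9 | step 2 | (1R)-2,4,4-trimethylcyclohex-2-en-1-yl acetate | CC1=CC(C)(C)CC[C@H]1OC(C)=O
F10 | step 2 | 1-(trimethylsilyloxy)-1-{[(1R)-2,4,4-trimethylcyclohex-2-en-1-yl]oxy}ethene | CC1=CC(C)(C)CC[C@H]1OC(=C)O[Si](C)(C)C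
F11 | step 2 | trimethylsilyl 2-[(1S)-2,6,6-trimethylcyclohex-2-en-1-yl]acetate | C[Si](C)(C)OC(=O)C[C@H]1C(C)(C)CCC=C1C
F12 | step 2 | 2-[(1S)-2,6,6-trimethylcyclohex-2-en-1-yl]acetic acid | OC(=O)C[C@H]1C(C)(C)CCC=C1C
F13 | step 2 | 2-[(1S)-2,6,6-trimethylcyclohex-2-en-1-yl]ethanol | OCC[C@H]1C(C)(C)CCC=C1C
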